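(The earlier runs and the new flask stem from a simulated flask from invented constants; the scatter is artificial.)

Q, the solid charged to the ochre flask, gives the curve to draw first. Its fall measures what enters solution as L, and E stays a small correction beside that, at 4.4% against 15.7% of L at 2 min.

| flask | Q | J | remark | time |
|---|---|---|---|---|
| ochre | 20 mM | 0.70 equiv | the very flask that is asked about, followed so far |  |
| green | 20 mM | 1 equiv | run made earlier |  |
| flask | 20 mM | 0.700 equiv |  | 10 min |

- ochre (time / s: E / %, L / %, Q / %): 25.0: 0.6, 8.0, 93.7; 50.0: 0.7, 12.1, 86.7; 80.0: 3.0, 13.3, 79.1; 90.0: 1.7, 15.4, 75.9; 120: 4.4, 15.7, 72.2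
- green (time / min: E / %, L / %, Q / %): 0.833: 2.6, 10.4, 87.7; 1.50: 4.7, 15.3, 79.1; 2.50: 4.5, 15.9, 66.3; 3.00: 5.2, 18.6, 60.1; 4.00: 6.5, 18.2, 48.8

(standard deviation of a reading: 1 percentage point)

1. amount of E at 10 min, in percent of the Q charged
2. concentration of L in solution at 5.0 min, in percent of saturation
3. the change that raises the amount of E at 10 min, in percent of the Q charged most ("none" if none brings more than 2 percentage points) (birch / larch / oak / none)
4. amount of E at 10 min, in percent of the Q charged, after oak

- birch: doubling the dissolution coefficient of Q, all else as stated
- larch: doubling the amount of J, all else as stated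
- oak: doubling the solubility of Q, all else as stated

- Q is a solid; its amount is given per volume of the solution
- the earlier runs were read with a standard deviation of 1 percentage point
- at the start none of Q is in solution
- L is what Q becomes in solution
- L means what is dissolved; the solid is not counted in it

The ochre run starts with this slope:

start: 3.02 mM min⁻¹

Ochre reads 72.2% of Q at 2 min, and green, with more J, averages 72.7% across its readings on either side of that time. So green's longer curve can serve for ochre. Its straight part gives this slope:

(79.1% − 48.8%) of 20 mM, over 2.50 min: 2.42 mM min⁻¹

This is the dissolving flow, the amount of Q per litre entering solution each minute while solid lasts. It is slower than the start of the ochre run. It is a pseudo-zero-order feed, counted in mM and not as a share of the charge. Carried forward from the last green reading, it draws the rest of the curve: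

Q at 5.0 min: 36.7%

knee, where Q reaches zero: 8.03 min

The knee comes before the asked time, so Q should stand at its level of zero by then, and L should have lost its feed.

The forecast gave 11%, 50%, oak and 15%, on the ground: “Oak raises the driving force most”.

The ochre flask gives 6.59% of E, and L at 41.9% of saturation at 5.0 min. The answer to the choice is none: birch adds 0.63 percentage points, larch 1.1 points and oak 0.69 points, each under 2 points. After oak, E is 7.28%.

    2 L → D (k = 1.40 M⁻¹ s⁻¹)
    L + J ⇌ E (K = 380 M⁻¹, k = 0.460 M⁻¹ s⁻¹)
    Q ⇌ L, rate k3*(cs3 - [L]) while solid is left; crystals form when [L] > cs3 (solubility = 8.40 mM, k = 0.00750 s⁻¹)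
    2 J → X (k = 0.650 M⁻¹ s⁻¹)

The ochre flask reads 38.1% of Q at 5.00 min, beside the reckoned 36.7%, and 0% at 10.0 min, past the knee. A heavier flask holds 80 mM of Q at the same equivalents and time. The flow, being in mM, is taken unchanged there:

Q left: 69.7%

The knee of that flask lies beyond the asked time. The heavier flask reads 70.8% of Q, with E at 2.18%, at 10.0 min.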